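**Strategy.** Everything rests on making the bond between ring carbon C4 of the tetrahydrofuran and its benzylic CH2 by C-benzylation of a lactone enolate. The step exploits the 1,4-dioxygenated chain C5–C4–C3–CH2O (ring CH2, both ring CH, the ester CH2): closed between C5 and the exocyclic CH2O carbon instead of between C5 and C2, it is a γ-butyrolactone on which the 3,4-cis pattern of the target is the easy trans pattern. In one pot a lithiated aryl dithiane adds to (5R)-5-menthyloxybutenolide and the enolate is benzylated, fixing C3 and C4 absolutely. The precursor is therefore a dithianyl acetal-lactone enolate; reduction and a stereoconvergent cationic ring closure then build the real ring.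

Key step: step 2

Remark: (5R)-5-(l-menthyloxy)furan-2(5H)-one and 3,4-dimethoxybenzyl bromide are taken as purchased materials; the bromide is used freshly because it degrades on storage. "l-Menthyl" means (1R,2S,5R)-2-isopropyl-5-methylcyclohexyl throughout.

Step 1
Reactants: 1 3,4-dimethoxybenzaldehyde; 2 propane-1,3-dithiol
Product: 3 2-(3,4-dimethoxyphenyl)-1,3-dithiane
Conditions: BF3·OEt2 (cat.), CH2Cl2, 0 °C → rt
Reagents that add atoms: none
Why: Lewis acid-catalysed dithioacetalisation of an aromatic aldehyde, which forms no stereocentre and gives the acyl-anion equivalent for the aryl-bearing ring carbon.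

Step 2
Reactants: 3 2-(3,4-dimethoxyphenyl)-1,3-dithiane; 4 (5R)-5-(l-menthyloxy)furan-2(5H)-one; 5 3,4-dimethoxybenzyl bromide
Product: 8 (3R,4R,5R)-3-(3,4-dimethoxybenzyl)-4-[2-(3,4-dimethoxyphenyl)-1,3-dithian-2-yl]-5-(l-menthyloxy)dihydrofuran-2(3H)-one, via lithiated dithiane 6 (not isolated), via lactone lithium enolate 7 (not isolated)
Conditions: n-BuLi, THF, −78 → −20 °C; 4, −78 °C; then 5, DMPU, −78 → 0 °C
Reagents that add atoms: none
Why: The sulfur-stabilised aryl anion 6 adds 1,4 to butenolide 4, and the lactone enolate 7 so formed is C-benzylated in an SN2 reaction by bromide 5, which creates the bond between the future ring carbon C4 and the benzylic CH2 and joins the two aryl-bearing halves. The closest known reaction type is the three-component Michael addition/enolate alkylation of lithiated 2-aryl-1,3-dithianes on 5-alkoxy-2(5H)-furanones used for dibenzylbutyrolactone lignans. No ring is closed in this step. The β-stereocentre (lactone C4) is controlled by the acetal centre C5, because the anion adds anti to the menthyloxy group, and the α-stereocentre (lactone C3) is controlled by C4, because the bromide approaches the enolate face anti to the bulky dithianyl group, so the product should be trans,trans and of one absolute configuration fixed by (5R)-4. The step needs 1,4- over 1,2-addition, which the soft aryl- and sulfur-stabilised anion secures, and clean mono-C-alkylation, which the lithium enolate, the polar additive and the tertiary, flanked product α-carbon secure. The trans relationship made on this lactone ring is the 3,4-cis relationship of the tetrahydrofuran, since that ring is later closed through the other oxygen.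

Step 3
Reactants: 8 (3R,4R,5R)-3-(3,4-dimethoxybenzyl)-4-[2-(3,4-dimethoxyphenyl)-1,3-dithian-2-yl]-5-(l-menthyloxy)dihydrofuran-2(3H)-one
Product: 9 (3R,4R,5R)-3-(3,4-dimethoxybenzyl)-4-(3,4-dimethoxybenzoyl)-5-(l-menthyloxy)dihydrofuran-2(3H)-one
Conditions: MeI, CaCO3, MeCN/H2O (9:1), 45 °C
Reagents that add atoms: water, O
Why: Alkylative thioacetal hydrolysis (S-methylation, aryl-stabilised thionium ion, attack of water) should release the aryl ketone under near-neutral conditions that spare the acetal lactone, and the ketone α-centre already sits in the thermodynamically preferred trans,trans arrangement.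

Step 4
Reactants: 9 (3R,4R,5R)-3-(3,4-dimethoxybenzyl)-4-(3,4-dimethoxybenzoyl)-5-(l-menthyloxy)dihydrofuran-2(3H)-one
Product: 10 (2R,3R)-2-(3,4-dimethoxybenzyl)-3-[(3,4-dimethoxyphenyl)(hydroxy)methyl]butane-1,4-diol (both carbinol epimers)
Conditions: LiAlH4 (excess, inverse addition), THF, 0 °C → rt; aqueous NaOH work-up
Reagents that add atoms: none
Why: Hydride reduction of the ketone, the lactone carbonyl and the aldehyde unmasked when the menthyl hemiacetal collapses should give the triol and free menthol, with fast reduction of the transient aldehyde outrunning enolisation so that the two backbone centres are kept, while the new carbinol centre forms as a mixture that step 5 corrects.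

Step 5
Reactants: 10 (2R,3R)-2-(3,4-dimethoxybenzyl)-3-[(3,4-dimethoxyphenyl)(hydroxy)methyl]butane-1,4-diol
Product: 11 [(2S,3R,4R)-4-(3,4-dimethoxybenzyl)-2-(3,4-dimethoxyphenyl)tetrahydrofuran-3-yl]methanol
Conditions: CSA (10 mol %), 4 Å MS, CH2Cl2, 0 °C → rt
Reagents that add atoms: none
Why: Acid-catalysed dehydrative cycloetherification (SN1) in which both carbinol epimers ionise to the same 3,4-dimethoxybenzylic cation, the remote primary hydroxyl closes the five-membered ring (the nearer one could only give an oxetane), and closure through the less crowded arrangement, with re-ionisation of any cis isomer, should place the aryl group trans to the adjacent CH2OH (2S).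

Step 6
Reactants: 11 [(2S,3R,4R)-4-(3,4-dimethoxybenzyl)-2-(3,4-dimethoxyphenyl)tetrahydrofuran-3-yl]methanol; 12 angelic acid, (2Z)-2-methylbut-2-enoic acid
Product: 13 leoligin, [(2S,3R,4R)-4-(3,4-dimethoxybenzyl)-2-(3,4-dimethoxyphenyl)tetrahydrofuran-3-yl]methyl (2Z)-2-methylbut-2-enoate
Conditions: PPh3, DIAD, THF, 0 °C → rt
Reagents that add atoms: none
Why: Mitsunobu esterification activates the primary alcohol and uses the acid only as a carboxylate nucleophile, so the Z double bond should survive without the Z→E isomerisation that acyl activation of angelic acid invites, and no stereocentre is touched.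

**Compound list**

1 | 3,4-dimethoxybenzaldehyde | O=Cc1ccc(OC)c(OC)c1 | starting material
2 | propane-1,3-dithiol | SCCCS | starting material
3 | 2-(3,4-dimethoxyphenyl)-1,3-dithiane | COc1ccc(C2SCCCS2)cc1OC | intermediate
4 | (5R)-5-{[(1R,2S,5R)-2-isopropyl-5-methylcyclohexyl]oxy}furan-2(5H)-one | O=C1O[C@@H](O[C@@H]2C[C@H](C)CC[C@H]2C(C)C)C=C1 | starting material
5 | 3,4-dimethoxybenzyl bromide | BrCc1ccc(OC)c(OC)c1 | starting material
6 | 2-(3,4-dimethoxyphenyl)-2-lithio-1,3-dithiane | [Li]C1(c2ccc(OC)c(OC)c2)SCCCS1 | intermediate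
7 | lithium (4R,5R)-4-[2-(3,4-dimethoxyphenyl)-1,3-dithian-2-yl]-5-(l-menthyloxy)-4,5-dihydrofuran-2-olate | [Li]OC1=C[C@@H](C2(c3ccc(OC)c(OC)c3)SCCCS2)[C@H](O[C@@H]2C[C@H](C)CC[C@H]2C(C)C)O1 | intermediate
8 | (3R,4R,5R)-3-(3,4-dimethoxybenzyl)-4-[2-(3,4-dimethoxyphenyl)-1,3-dithian-2-yl]-5-(l-menthyloxy)dihydrofuran-2(3H)-one | O=C1O[C@@H](O[C@@H]2C[C@H](C)CC[C@H]2C(C)C)[C@H](C2(c3ccc(OC)c(OC)c3)SCCCS2)[C@H]1Cc1ccc(OC)c(OC)c1 | intermediate
9 | (3R,4R,5R)-3-(3,4-dimethoxybenzyl)-4-(3,4-dimethoxybenzoyl)-5-(l-menthyloxy)dihydrofuran-2(3H)-one | O=C1O[C@@H](O[C@@H]2C[C@H](C)CC[C@H]2C(C)C)[C@H](C(=O)c2ccc(OC)c(OC)c2)[C@H]1Cc1ccc(OC)c(OC)c1 | intermediate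
10 | (2R,3R)-2-(3,4-dimethoxybenzyl)-3-[(3,4-dimethoxyphenyl)(hydroxy)methyl]butane-1,4-diol, carbinol epimers | OC[C@H](C(O)c1ccc(OC)c(OC)c1)[C@@H](Cc1ccc(OC)c(OC)c1)CO | intermediate
11 | [(2S,3R,4R)-4-(3,4-dimethoxybenzyl)-2-(3,4-dimethoxyphenyl)tetrahydrofuran-3-yl]methanol | OC[C@H]1[C@@H](Cc2ccc(OC)c(OC)c2)CO[C@@H]1c1ccc(OC)c(OC)c1 | intermediate
12 | angelic acid, (2Z)-2-methylbut-2-enoic acid | C/C=C(/C)C(=O)O | starting material
13 | leoligin | C/C=C(/C)C(=O)OC[C@H]1[C@@H](Cc2ccc(OC)c(OC)c2)CO[C@@H]1c1ccc(OC)c(OC)c1 | target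

**Step count and risks**

Total steps: 6. Longest linear sequence: 6 steps (1 → 3 → 8 → 9 → 10 → 11 → 13).

Risk 1, step 2. The SN2 benzylation of the hindered enolate may be slow, so that proton transfer or retro-Michael loss of the dithiane on warming erodes yield and trans selectivity. The fallback sets out from 3 and 4 and comes back at 8. Enolate 7 is made as before but trapped at −78 °C with aldehyde 1, a much faster electrophile, to give the aldol adduct (3S,4R,5R)-3-[(3,4-dimethoxyphenyl)(hydroxy)methyl]-4-[2-(3,4-dimethoxyphenyl)-1,3-dithian-2-yl]-5-(l-menthyloxy)dihydrofuran-2(3H)-one F1, again anti to the dithianyl group. The benzylic hydroxyl is converted with 1,1'-thiocarbonyldiimidazole (DMAP cat., CH2Cl2, reflux) into the O-(imidazol-1-ylthiocarbonyl) derivative F2. Barton–McCombie deoxygenation (Bu3SnH, AIBN, toluene, 80 °C) removes it and should return 8. The radical route avoids the benzylic cation, which the neighbouring aryl ring would capture.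

Risk 2, step 5. The benzylic cation may be captured by the second dimethoxyphenyl ring (Friedel–Crafts closure to an aryltetralin), or the ring may close without full 2,3-trans selectivity. The fallback sets out from 8 and comes back at 11. Raney nickel (EtOH/THF) desulfurises the dithiane to (3R,4R,5R)-3,4-bis(3,4-dimethoxybenzyl)-5-(l-menthyloxy)dihydrofuran-2(3H)-one F3. LiAlH4 then gives the C2-symmetric diol (2R,3R)-2,3-bis(3,4-dimethoxybenzyl)butane-1,4-diol F4. DDQ (1 equiv, CH2Cl2, NaHCO3, 0 °C) abstracts a benzylic hydride, and the ion pair is trapped by the δ-hydroxyl under non-acidic conditions. The two benzylic positions are equivalent by symmetry, so either one should lead to 11.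

Risk 3, step 3. Cleavage of the hindered thioacetal may be incomplete, or menthol may be lost by β-elimination from the β-alkoxy ketone. The fallback sets out from 8 and comes back at 10. LiAlH4 is applied first, giving (2R,3R)-2-(3,4-dimethoxybenzyl)-3-[2-(3,4-dimethoxyphenyl)-1,3-dithian-2-yl]butane-1,4-diol F5, which no longer carries the sensitive acetal. Hg(ClO4)2/CaCO3 in aqueous THF then unmasks (2R,3R)-2-(3,4-dimethoxybenzyl)-3-(3,4-dimethoxybenzoyl)butane-1,4-diol F6, expected to sit largely as its cyclic hemiketal. NaBH4/CeCl3 (MeOH, −20 °C) reduces it to 10.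

Further compounds
F1 | step 2 | (3S,4R,5R)-3-[(3,4-dimethoxyphenyl)(hydroxy)methyl]-4-[2-(3,4-dimethoxyphenyl)-1,3-dithian-2-yl]-5-(l-menthyloxy)dihydrofuran-2(3H)-one, carbinol epimers | O=C1O[C@@H](O[C@@H]2C[C@H](C)CC[C@H]2C(C)C)[C@H](C2(c3ccc(OC)c(OC)c3)SCCCS2)[C@H]1C(O)c1ccc(OC)c(OC)c1
F2 | step 2 | O-(1H-imidazol-1-ylthiocarbonyl) derivative of F1 | O=C1O[C@@H](O[C@@H]2C[C@H](C)CC[C@H]2C(C)C)[C@H](C2(c3ccc(OC)c(OC)c3)SCCCS2)[C@H]1C(OC(=S)n2ccnc2)c1ccc(OC)c(OC)c1
F3 | step 5 | (3R,4R,5R)-3,4-bis(3,4-dimethoxybenzyl)-5-(l-menthyloxy)dihydrofuran-2(3H)-one | O=C1O[C@@H](O[C@@H]2C[C@H](C)CC[C@H]2C(C)C)[C@H](Cc2ccc(OC)c(OC)c2)[C@H]1Cc1ccc(OC)c(OC)c1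
F4 | step 5 | (2R,3R)-2,3-bis(3,4-dimethoxybenzyl)butane-1,4-diol | OC[C@H](Cc1ccc(OC)c(OC)c1)[C@@H](Cc1ccc(OC)c(OC)c1)CO
F5 | step 3 | (2R,3R)-2-(3,4-dimethoxybenzyl)-3-[2-(3,4-dimethoxyphenyl)-1,3-dithian-2-yl]butane-1,4-diol | OC[C@H](C1(c2ccc(OC)c(OC)c2)SCCCS1)[C@@H](Cc1ccc(OC)c(OC)c1)CO
F6 | step 3 | (2R,3R)-2-(3,4-dimethoxybenzyl)-3-(3,4-dimethoxybenzoyl)butane-1,4-diol | OC[C@H](C(=O)c1ccc(OC)c(OC)c1)[C@@H](Cc1ccc(OC)c(OC)c1)CO
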